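Which of these four flasks ends with the most target, and how much does each hold?

| setting | north-east | south-east | north | south-west |
|---|---|---|---|---|
| starting material | 0.20 M | 0.20 M | 0.20 M (fed, over 12 h) | 0.20 M |
| coupling partner | 0.240 M (fed, over 12 h) | 0.240 M | 0.240 M | 0.240 M (fed, over 12 h) |
| second substrate | 0.400 M | 0.400 M | 0.400 M | 0.400 M |
| protic impurity | 0.0400 M | 0.0400 M | 0.0400 M | 0.0400 M |
| temperature | 25 °C | 25 °C | 25 °C |  |
| time | 15 h | 15 h | 15 h | 15 h |
| remark | all else is in the flask from the start; the feed brings no volume worth counting | everything together at the start | all else is in the flask from the start; the feed brings no volume worth counting | the addition at −15 °C, then warmed to 25 °C; the feed brings no volume worth counting |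

    starting material + coupling partner ⇌ target (K1 = 11 M⁻¹, k1 = 4.93 × 10⁻⁴ M⁻¹ s⁻¹, Ea1 = 76.0 kJ mol⁻¹, ΔH1 = −51.0 kJ mol⁻¹)
    second substrate + coupling partner ⇌ second product (K2 = 3.82 M⁻¹, k2 = 1.95 × 10⁻⁵ M⁻¹ s⁻¹, Ea2 = 76.0 kJ mol⁻¹, ΔH2 = −10.0 kJ mol⁻¹)
    second substrate + protic impurity → quenched substrate (k3 = 0.00224 M⁻¹ s⁻¹, Ea3 = 74.0 kJ mol⁻¹)
    coupling partner → decomposed reagent (k4 = 3.19 × 10⁻⁴ s⁻¹, Ea4 = 100 kJ mol⁻¹)
    target ⇌ isomer of the product (K5 = 0.329, k5 = 8.96 × 10⁻⁵ s⁻¹, Ea5 = 96.0 kJ mol⁻¹, ΔH5 = 51.0 kJ mol⁻¹)
    (constants at 25 °C)

1. the flask that comes out highest in amount of target, in percent of the starting material charged, or "all alike" when all lie within 1.5 percentage points (north-east / south-east / north / south-west / all alike)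
2. target at the end, in percent of the starting material charged, north-east
3. target at the end, in percent of the starting material charged, south-east
4. target at the end, in percent of the starting material charged, north
5. target at the end, in percent of the starting material charged, south-west

- at 25 °C the constants are as listed, elsewhere as the activation energies and enthalpies make them

*What happens to the coupling partner at 25 °C?*

It decomposes, and it couples with the starting material. At full charge the two losses together make a pseudo-first-order sink of 1.50 h⁻¹. The route through the second substrate is far slower than decomposition, so I drop it.

*Is target safe once it is made?*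

No. Target and isomer trade quickly, with a relaxation half-life of 0.532 h (taken in north), short against the 15 h run. I therefore treat them as one pool, of which target holds 75.2%. The target part runs back to starting material and partner, so, if I count none of the released partner as coupling again, the pool drains at the leak, the reverse coupling constant times the target's share: 0.121 h⁻¹. That is a half-life of 5.73 h.

*Then integrate.*

Holding starting material at its charge, the pool gains from a partner that falls exponentially and loses by the leak. This gives pool = crop × (exp(−leak × time) − exp(−sink × time)), with a crop of 0.0616 M. In south-east I let the sink term die by the end, since its half-life is much shorter than the run. Target there comes to 3.75%.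

*South-west: does the partner survive the cold feed?*

Its decomposition constant at −15 °C is 0.00222 h⁻¹, which is 2.66% over the 12 h feed even for partner present from the start. So I start the warm stage with the whole charge, ignore cold coupling, and run the clock for the 3.00 h left. That gives 15.9%.

*And the feeds at 25 °C?*

In north-east I put the partner at feed rate over sink, 0.0133 M. The pool fills against the leak, drains after the feed and collects a small tail, which gives 8.98%. In north the partner's decomposition half-life of 0.604 h is far shorter than the feed. By that half-life, 0.0101 M of starting material has come in, so in north I count coupling as a far slower loss of partner than decomposition, and the integral gives 0.328%. My pick is south-west.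

The forecast also names south-west. It gives north-east 8.5% (6.5% to 10.5%), south-east 4.9% (3.8% to 6.2%), north 0.5% (0.3% to 1%) and south-west 16% (13% to 19%). Its figures differ from mine, but its order is the same. Its ground for the winner is that “the cold feed merely stockpiles the partner with little decomposition”.

The simulation puts south-west highest at 14.9%, with north-east at 8.84%, south-east at 4.77% and north at 0.476%. Beside the target in south-west stands 4.88% of isomer. The leak leaves 69.6% of a pool through the warm hours of south-west, and 16.3% through the whole run of south-east. In north-east, target stood at 11.0% after 12.0 h. The leak alone takes that to 7.65% by 15.0 h, the flask then holds 8.84%, and coupling partner stood at 6.62% of its charge when those hours began.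

The constants used here were drawn at random within sensible limits; no experiment stands behind them.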